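Sunday's run ended with 23.6% target and 14.5% substrate, so 61.9% of the charge stood in no reading. We assume this unseen sink competes with partner for substrate.

in all of them: substrate 0.060 M

| flask | partner | temperature | remark | time |
|---|---|---|---|---|
| Sunday's | 0.40 M | −5 °C | run made earlier |  |
| Friday's | 0.55 M | 8 °C | run made earlier |  |
| amber | 0.300 M | 0 °C |  | 30 h |
| blue | 0.500 M | 15 °C |  | 30 h |

| run | time / h | target / % | substrate / % |
|---|---|---|---|
| Sunday's | 1.50 | 5.2 | 89.2 |
| Sunday's | 2.50 | 8.9 | 77.7 |
| Sunday's | 4.00 | 10.2 | 65.0 |
| Sunday's | 6.00 | 13.2 | 51.9 |
| Sunday's | 10.0 | 17.4 | 35.2 |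
| Sunday's | 15.0 | 22.4 | 22.7 |
| Sunday's | 20.0 | 23.6 | 14.5 |
| Friday's | 3.00 | 24.5 | 22.8 |
| Friday's | 6.00 | 21.9 | 11.6 |
| Friday's | 10.0 | 22.2 | 7.5 |
| Friday's | 12.0 | 20.2 | 5.4 |
| Friday's | 15.0 | 19.5 | 4.8 |
| Friday's | 20.0 | 18.1 | 4.9 |

(each reading ± 1 percentage point)

- the flask that ends with the higher amount of target, in percent of the substrate charged, or "neither" when 2 percentage points or less lies between them (amber / blue / neither)
- final target, as a percentage of the substrate charged, in amber
- final target, as a percentage of the substrate charged, in blue

- a reading or a percentage of target counts all its forms, free or not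

Our reckoning runs in steps.

1. Sunday's last reading gives 0.690 /M. This g is target read per substrate consumed, per molar of partner: a selectivity scaled by the partner charge. Friday's first reading gives 0.577 /M.

2. Taking substrate loss as first order in each, the rate constants read from these runs are 0.241 /M/h for Sunday's and 0.896 /M/h for Friday's. Interpolating the logarithm to 0 °C gives 0.400 /M/h, so we reckon that amber keeps 2.74% substrate at 30 h.

3. We then put amber's target at g times its partner times its conversion, 20.1%.

4. Friday's target readings fell by 6.4 percentage points in 17.0 h. We stretch that to 27.0 h and warm it to 15 °C with the same temperature ratio as the rate, so we reckon that blue loses 21 points.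

5. The weak link is g, which reads lower in Friday's run, the warmer one and also the one with more partner. So we reforge it, assuming that the difference is one of temperature. Interpolated to amber's temperature it is 0.647 /M, which gives amber 18.9%. Friday's value, with blue's substrate taken as consumed, gives blue 8.25%. We commit to these, which put amber higher than blue.

The forecast differs in both numbers: 24% for amber, 12% for blue, with amber the higher. On blue it says: “Its loss, assuming a higher activation energy, is about 0.04 /h for some 27 h”.

Amber ends at 15.2% and blue at 0.631%, so amber is higher. At the end amber holds 11.9% crystals, counted in its target, and blue 0%.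

    substrate + partner ⇌ target (K = 2.70 /M, k = 0.320 /M/h, Ea = 71.0 kJ/mol, ΔH = −75.0 kJ/mol)
    substrate + target → side product (k = 21.0 /M/h, Ea = 48.0 kJ/mol)
    crystals ⇌ target, rate k3*(cs3 - [target]) while solid is left; crystals form when [target] > cs3 (solubility = 2.10 mM, k = 1.10 /h)
    (constants at 0 °C)

Put to amber's conversion of 95.2%, g gives 19.7%. In the neighbouring flask, like amber but with 1.2 M partner and 0.98% substrate left, g gives 82.0%, and that flask holds 45.3%.

(Readings and results were computed from invented constants, noise included.)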